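## Structural features

The target is an unbranched C20 chain whose C1–C5 end is closed through O5 into a six-membered 4-hydroxy-5,6-dihydro-2H-pyran-2-one. This ring is the enol form of a β-keto-δ-lactone, with C1 as carbonyl, C2=C3 as the enol double bond and C5 as its only sp3 stereocentre. C5 carries the open chain C6–C20, a 2,4,6-trihydroxypentadecyl group in which C7, C9 and C11 are secondary carbinols and C12–C20 is a plain nonyl tail. The four stereocentres C5 (R), C7 (R), C9 (S) and C11 (S) are separated by single methylene groups, so each stands 1,3 to the next: C5/C7 syn, C7/C9 anti, C9/C11 syn. The fragile part is the enolised β-keto lactone, a vinylogous acid that opens under base, can lose O5 by β-elimination, and whose open β-keto acid decarboxylates. The difficulty is not the skeleton, which is a string of acetate units. It lies in relaying configuration across four nearly identical carbinols, with a change from syn to anti in the middle, and in telling O5 from O7, O9 and O11 so that only O5 is acylated by C1. The key step uses the syn-1,3-diol C5/C7: it alone fits a chair 2-phenyl-1,3-dioxane (ring atoms O5, C5, C6, C7, O7 and the acetal carbon) with every substituent equatorial, so the O–C7 bond can be formed under equilibrium control from the single purchased centre C5. The same acetal marks O5 and O7 as a pair and leaves a vinyl group (C8=C9) from which C9 and C11 are relayed.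

## Logic of the disconnections

21 to 19. The lactone bond C1–O5 is cut, and the four hydroxyls are replaced by two cyclic acetals (O5/O7 and O9/O11). The acidic enol lactone is the least robust part and is formed last; 19 has no free hydroxyl and no free acid. The gain is the loss of the ring and of all polar groups. The demand is that a single acid treatment unveils O5 (passing through 20) no later than C1 is activated, and that O5 rather than O7 closes the ring; six- against eight-membered closure secures this.

19 to 18. The C2–C3 bond is cut. C3 is an ester carbonyl from the start of the route and C1–C2 is one acetate unit, so a crossed Claisen condensation is the natural forward step. The gain is a plain ethyl ester in place of the β-keto ester. The demand is an enolate that does not self-condense, a substrate without free hydroxyls, and conditions under which the β-oxygen O5 is not expelled.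

18 to 17 to 15. The two ketal C–O bonds are cut (protection only), then the C11–H bond. With C11 as a ketone, the C9 hydroxyl can direct hydride delivery and set the syn relation. The gain is one stereocentre less and an aldol retron. The demand is a chelation-controlled reduction that leaves the ethyl ester alone.

15 to 11 and 14, and 14 to 12 through 13. The C9–C10 bond is cut. This splits the molecule into the C3–C9 piece and the C10–C20 lipid tail, which is a cheap methyl ketone, and places the new carbinol C9 1,3 to the existing C7 oxygen. The gain is the most convergent cut of the route. The demand is an open-transition-state aldol that is 1,3-anti, spares the acetal, and uses the terminal enol silane.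

11 to 10 to 8. The C9 aldehyde is traced back through the C9 alcohol to the terminal alkene C8=C9 (C9–O bond, through 9). The vinyl group is exactly what the key step leaves behind. The gain is that no carbon has to be added or removed. The demand is anti-Markovnikov hydration and a mild oxidation that tolerate ester and acetal.

8 to 5 and 6, through 7. The O–C7 bond and the two acetal C–O bonds are cut. This removes the C7 stereocentre and the ring and leaves an allylic alcohol with one stereocentre, C5. The gain is that C7 need not be set by a reagent. The demand is a reversible 1,3-shift of the allylic oxygen coupled to acetal formation that runs to the thermodynamic isomer.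

5 to 3 and 4. The C7=C8 double bond is cut. Cross-metathesis attaches C8–C9 with its oxygen from a symmetrical C4 diol. The gain is a simple homoallylic alcohol. The demand is selectivity for the cross product; alkene geometry is unimportant because the next step erases it.

3 to 2 to 1. The C6–C7 bond is cut (vinyl onto the epoxide terminus), then the epoxide C–O bond back to the chlorohydrin. C5 is bought with its configuration. The demand is that epoxide opening outruns ester attack and base-induced ring opening.

## Other disconnections considered

Alternative 1: Both C–C bonds at C9 are cut (C8–C9 and C9–C10). Forward, lithiated 2-(tert-butyldimethylsilyl)-1,3-dithiane A2 opens (2S)-2-nonyloxirane A3 at its terminal carbon. A polar cosolvent then triggers 1,4-migration of silicon from carbon to the new alkoxide (Brook rearrangement), and the regenerated dithiane anion opens (2S)-2-(prop-2-en-1-yl)oxirane A4 to give (2S)-1-{2-[(2S)-2-(tert-butyldimethylsilyloxy)undecyl]-1,3-dithian-2-yl}pent-4-en-2-ol A1, the C4–C20 portion.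
- In its favour: two C–C bonds in one flask, O11 (silylated) and O7 (free) differentiated automatically, and C7 and C11 bought as epoxide centres rather than induced. A single hydroxyl-directed anti reduction of the unmasked C9 ketone from O7 would then set C9.
- Against it here: two enantiopure epoxides each need their own preparation, the dithiane must later be hydrolysed in the presence of an alkene, and the C1–C5 end is not addressed. C5 would still have to be set syn to C7 from the terminal alkene, and an acetoacetate-type aldol on the derived aldehyde has an innate 1,3-anti bias, which is the wrong sense.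
- Comparison: for the C7–C11 region A1 is the better construct, because the C9/C11 relation does not depend on the facial selectivity of an aldol, and its key step builds more skeleton per operation. For C5/C7 the chosen plan is stronger, since the syn relation comes from equilibrium. Mechanistically it is kinetic carbanion chemistry at low temperature against a catalytic equilibration. The overall step count should be similar or higher once epoxide synthesis, dithiane removal and the lactone end are added.

Alternative 2: The C3–C4 and C6–C7 bonds are cut. Forward, the oxyallyl cation generated from 1,1,3,3-tetrabromopropan-2-one A7 with a Zn–Cu couple adds across furan A6 in a [4+3] cycloaddition, and the remaining bromines are removed reductively in the same operation, giving meso 8-oxabicyclo[3.2.1]oct-6-en-3-one A5. By atom count its seven carbons map onto C2–C8: ketone C5, bridgeheads C3 and C7, olefinic carbons C2 and C8.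
- In its favour: bulk starting materials, one step to a rigid bicycle, access to either enantiomeric series by desymmetrisation, and very reliable facial control for reducing the C5 ketone.
- Against it here: C3 of the target is trigonal, so one of the two bridgehead centres is discarded. The ether bridge must be detached from C3 and C3 oxidised, the meso ketone must be desymmetrised, the olefin must be cleaved and one end extended by C1, and C9–C20 would still need the same aldol and reduction relay as the chosen plan.
- Comparison: A5 is the better choice on cost and scalability of raw materials, and equal in using ring conformation to control a 1,3-relation. It is weaker on structure (stereochemical content that the target does not need) and on step economy (a long sequence of ring cleavage and oxidation-state adjustment). Mechanistically it uses stoichiometric zinc, where the chosen step is catalytic.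

Alternative 3: The C2–C3 bond is cut at the very end. Forward, methyl (3R,5R)-3-(2-bromoacetoxy)-5-[(tert-butyldimethylsilyl)oxy]-6-[(4S,6S)-2,2-dimethyl-6-nonyl-1,3-dioxan-4-yl]hexanoate A9 is converted into its ester enolate, reductively or with an amide base. The enolate attacks the C3 methyl ester (Dieckmann closure) to give the protected target (6R)-6-{(2R)-2-[(tert-butyldimethylsilyl)oxy]-3-[(4S,6S)-2,2-dimethyl-6-nonyl-1,3-dioxan-4-yl]propyl}-4-hydroxy-5,6-dihydro-2H-pyran-2-one A8.
- In its favour: the C1–O5 ester bond is made by ordinary acylation of one defined hydroxyl, so ring size and regiochemistry are not left to a competition between O5 and O7, and no free β-keto acid appears. On this point A8 is the better end game than the acid-mediated closure of the chosen plan.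
- Against it here: it is a ring-closing tactic and sets no stereocentre. O5 must be the only free hydroxyl, which needs three differentiated protecting groups where the chosen plan keeps O5/O7 in one acetal. The β-acyloxy ester can eliminate under basic enolisation, and attack of an ester enolate on an unactivated ester is slow.
- Comparison: it is equal to the Claisen step of the chosen plan in skeletal bonds formed (one C–C bond). It costs two to three more steps for protecting-group differentiation. It could be grafted onto intermediates of the chosen route if the final step fails.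

Key step: step 4

Assumption: the target is made and drawn as the 4-hydroxy enol tautomer of the β-keto-δ-lactone; the keto form would equilibrate to it.

Remarks on the chemistry:
- The configuration of 1 and the all-cis dioxane of 8 were checked atom by atom against the target; no structure needed correction.
- Hydroboration–oxidation ends at the C9 alcohol, so the aldehyde needs its own oxidation (steps 5 and 6).
- The C9/C11 diol is masked before the Claisen condensation (step 10).
- 5 can be used as an E/Z mixture, because the allylic shift erases alkene geometry.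
- CIP descriptors at C7, C9 and the acetal carbon change along the route only because substituent priorities change; no centre is inverted.

## Route

Step 1
Reactants: 1 ethyl (3S)-4-chloro-3-hydroxybutanoate
Product: 2 ethyl 2-[(2S)-oxiran-2-yl]acetate
Conditions: Ag2O (1.5 equiv), DME, 60 °C, dark
Reagents that add atoms: none
Why: Ag2O acts as a mild, insoluble base and halophile, so the hydroxyl closes on C4 by intramolecular SN2 (Williamson-type epoxide formation) while AgCl precipitates; the carbinol centre is not touched, and the absence of soluble alkoxide limits base-induced opening of the β,γ-epoxy ester.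

Step 2
Reactants: 2 ethyl 2-[(2S)-oxiran-2-yl]acetate
Product: 3 ethyl (3R)-3-hydroxyhex-5-enoate
Conditions: CH2=CHMgBr (1.5 equiv), CuI (10 mol%), THF, −78 → −40 °C; aq. NH4Cl
Reagents that add atoms: vinylmagnesium bromide, C=C[Mg]Br
Why: Copper-catalysed Grignard opening of a terminal epoxide: the vinylcopper species attacks the unsubstituted carbon by SN2 much faster than the Grignard reagent adds to the ethyl ester at low temperature; the C–O bond at the stereocentre is untouched, and the descriptor becomes R only through changed priorities.

Step 3
Reactants: 3 ethyl (3R)-3-hydroxyhex-5-enoate; 4 (Z)-but-2-ene-1,4-diol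
Product: 5 ethyl (3R,5E)-3,7-dihydroxyhept-5-enoate
Conditions: 4 (4 equiv), second-generation Grubbs catalyst (H2IMes)(PCy3)Cl2Ru=CHPh (3 mol%), CH2Cl2, 40 °C
Reagents that add atoms: none
Why: Olefin cross-metathesis of a terminal alkene with an excess of the symmetrical internal diol; secondary metathesis should favour the E-disubstituted alkene, free hydroxyls and the ester are tolerated, and residual Z isomer need not be removed because both geometries converge in step 4.

Step 4
Reactants: 5 ethyl (3R,5E)-3,7-dihydroxyhept-5-enoate; 6 benzaldehyde dimethyl acetal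
Product: 8 ethyl 2-[(2S,4R,6S)-6-ethenyl-2-phenyl-1,3-dioxan-4-yl]acetate, via ethyl (3R,5S)-3,5-dihydroxyhept-6-enoate 7 (not isolated)
Conditions: Re2O7 (5 mol%), 6 (2 equiv), CH2Cl2, 0 °C → rt; Et3N quench
Reagents that add atoms: none
Why: Re2O7 esterifies the primary allylic hydroxyl O9 as a perrhenate, which undergoes a concerted chair-like [3,3]-sigmatropic shift that puts oxygen on C7 and the alkene at C8–C9; the closest known reaction type is this same oxo-rhenium 1,3-transposition of 2-ene-1,5-diols with acetal capture. The shift is reversible and not selective in itself, and alone it would favour the primary alcohol 5, so both C7 epimers of 7 are present only in small stationary amounts. The acidic perrhenate also ionises 6 to an oxocarbenium ion, which one hydroxyl of 7 captures with loss of methanol, and the second oxocarbenium ion is then closed by the other hydroxyl in a 6-endo-trig acetal exchange that forms the 1,3-dioxane. Only the transposed 1,3-diol can form a six-membered acetal (5 would need an eight-membered ring), so acetalisation drains the equilibrium towards oxygen on C7. The C7 centre is set under thermodynamic control by C5: acetal opening and back-transposition remain possible, and the mixture should settle on the chair with phenyl, vinyl and CH2CO2Et all equatorial, which exists only for the 5,7-syn diol. The acetal carbon follows in the same way (equatorial phenyl). The step needs positional selectivity (O on C7), ring-size selectivity and syn selectivity; all three come from the 1,3-relation of O5 to C7, and the lack of cation-stabilising groups on the allyl unit keeps the shift concerted and leaves the non-allylic C5 untouched.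

Step 5
Reactants: 8 ethyl 2-[(2S,4R,6S)-6-ethenyl-2-phenyl-1,3-dioxan-4-yl]acetate
Product: 10 ethyl 2-[(2R,4R,6R)-6-(2-hydroxyethyl)-2-phenyl-1,3-dioxan-4-yl]acetate, via B-alkyl-9-borabicyclo[3.3.1]nonane adduct 9 (not isolated)
Conditions: 9-BBN (1.3 equiv), THF, 0 °C → rt; then 30% H2O2, 3 M aq. NaOAc, 0 °C → rt
Reagents that add atoms: hydrogen peroxide, OO
Why: Hydroboration–oxidation: the bulky dialkylborane places boron on the terminal C9 and buffered peroxide replaces boron by hydroxyl; 9-BBN does not reduce the ester or touch the acetal, and the acetate buffer avoids saponification. No stereocentre is created.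

Step 6
Reactants: 10 ethyl 2-[(2R,4R,6R)-6-(2-hydroxyethyl)-2-phenyl-1,3-dioxan-4-yl]acetate
Product: 11 ethyl 2-[(2R,4R,6S)-6-(2-oxoethyl)-2-phenyl-1,3-dioxan-4-yl]acetate
Conditions: Dess–Martin periodinane (1.3 equiv), NaHCO3, CH2Cl2, 0 °C → rt
Reagents that add atoms: none
Why: Dess–Martin oxidation of a primary alcohol stops at the aldehyde under buffered, non-basic conditions, which should avoid β-elimination of O7 and acetal cleavage; the aldehyde is used directly.

Step 7
Reactants: 12 undecan-2-one
Product: 14 trimethyl(undec-1-en-2-yloxy)silane, via lithium undec-1-en-2-olate 13 (not isolated)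
Conditions: LiN(iPr)2 (1.05 equiv), THF, −78 °C; Me3SiCl (1.2 equiv), −78 °C → rt
Reagents that add atoms: chlorotrimethylsilane, C[Si](C)(C)Cl
Why: Kinetic deprotonation of the methyl ketone by the hindered amide removes a methyl proton preferentially and O-silylation traps the terminal enolate; any minor internal regioisomer would give a branched aldol that is removed after step 8.

Step 8
Reactants: 11 ethyl 2-[(2R,4R,6S)-6-(2-oxoethyl)-2-phenyl-1,3-dioxan-4-yl]acetate; 14 trimethyl(undec-1-en-2-yloxy)silane
Product: 15 ethyl 2-[(2R,4R,6R)-6-[(2R)-2-hydroxy-4-oxotridecyl]-2-phenyl-1,3-dioxan-4-yl]acetate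
Conditions: 14 (1.5 equiv), BF3·OEt2 (1.1 equiv), CH2Cl2, −78 °C; aq. NaHCO3
Reagents that add atoms: none
Why: Mukaiyama aldol through an open transition state: BF3 binds only the aldehyde oxygen, the C7–O dipole opposes the carbonyl dipole in the preferred conformer, and the enol silane approaches anti to the C7 ring residue, which should give the 1,3-anti (C7/C9) aldol; at −78 °C the activated aldehyde should react far faster than the dioxane acetal, and the ester is inert.

Step 9
Reactants: 15 ethyl 2-[(2R,4R,6R)-6-[(2R)-2-hydroxy-4-oxotridecyl]-2-phenyl-1,3-dioxan-4-yl]acetate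
Product: 17 ethyl 2-[(2R,4R,6R)-6-[(2S,4S)-2,4-dihydroxytridecyl]-2-phenyl-1,3-dioxan-4-yl]acetate, via diethylboron chelate 16 (not isolated)
Conditions: Et2BOMe (1.1 equiv), THF/MeOH 4:1, −78 °C; NaBH4 (1.2 equiv), −78 °C; AcOH, then MeOH co-evaporation
Reagents that add atoms: none
Why: Narasaka–Prasad reduction: the boron ties the C9 hydroxyl and the C11 ketone into a six-membered chelate and external hydride adds axially, which should give the 1,3-syn diol; NaBH4 at −78 °C does not reduce the ethyl ester.

Step 10
Reactants: 17 ethyl 2-[(2R,4R,6R)-6-[(2S,4S)-2,4-dihydroxytridecyl]-2-phenyl-1,3-dioxan-4-yl]acetate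
Product: 18 ethyl 2-[(2R,4R,6S)-6-{[(4R,6S)-2,2-dimethyl-6-nonyl-1,3-dioxan-4-yl]methyl}-2-phenyl-1,3-dioxan-4-yl]acetate
Conditions: Me2C(OMe)2 (5 equiv), PPTS (10 mol%), CH2Cl2, rt
Reagents that add atoms: 2,2-dimethoxypropane, COC(C)(C)OC
Why: Acid-catalysed transketalisation; a syn-1,3-diol readily forms the chair acetonide with both substituents equatorial, and the weak acid at room temperature should not scramble the more robust benzylidene acetal.

Step 11
Reactants: 18 ethyl 2-[(2R,4R,6S)-6-{[(4R,6S)-2,2-dimethyl-6-nonyl-1,3-dioxan-4-yl]methyl}-2-phenyl-1,3-dioxan-4-yl]acetate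
Product: 19 tert-butyl 4-[(2R,4R,6S)-6-{[(4R,6S)-2,2-dimethyl-6-nonyl-1,3-dioxan-4-yl]methyl}-2-phenyl-1,3-dioxan-4-yl]-3-oxobutanoate
Conditions: t-BuOAc (4 equiv), LiN(iPr)2 (4 equiv), THF, −78 °C; then 18, −78 → −30 °C; aq. NH4Cl
Reagents that add atoms: tert-butyl acetate, CC(=O)OC(C)(C)C
Why: Crossed Claisen condensation: the lithium enolate of tert-butyl acetate does not self-condense at −78 °C and adds to the ethyl ester; the β-keto ester formed is deprotonated at once by excess enolate and so protected from a second addition, all hydroxyls are masked, and the acetal oxygen O5 is a poor leaving group at this temperature.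

Step 12
Reactants: 19 tert-butyl 4-[(2R,4R,6S)-6-{[(4R,6S)-2,2-dimethyl-6-nonyl-1,3-dioxan-4-yl]methyl}-2-phenyl-1,3-dioxan-4-yl]-3-oxobutanoate
Product: 21 (6R)-4-hydroxy-6-[(2R,4S,6S)-2,4,6-trihydroxypentadecyl]-5,6-dihydro-2H-pyran-2-one, via (5R,7R,9S,11S)-5,7,9,11-tetrahydroxy-3-oxoicosanoic acid 20 (not isolated)
Conditions: CF3CO2H/H2O 9:1, 0 °C → rt; evaporate; aq. NaHCO3/MeOH, then 1 M HCl to pH 3
Reagents that add atoms: none
Why: Acid-mediated deprotection and lactonisation of a δ-hydroxy-β-keto tert-butyl ester: aqueous acid hydrolyses both acetals and ionises the tert-butyl ester, and O5 closes on C1 (6-exo-trig) to the δ-lactone, which enolises to the conjugated 4-hydroxypyranone as the thermodynamic sink. O7 could reach C1 only through an eight-membered ring and its hemiketal with C3 is reversible; no stereocentre is touched, and the bicarbonate wash cleaves any trifluoroacetate esters.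

## Compound list

1 | ethyl (3S)-4-chloro-3-hydroxybutanoate | CCOC(=O)C[C@H](O)CCl | starting material
2 | ethyl 2-[(2S)-oxiran-2-yl]acetate | CCOC(=O)C[C@H]1CO1 | intermediate
3 | ethyl (3R)-3-hydroxyhex-5-enoate | CCOC(=O)C[C@H](O)CC=C | intermediate
4 | (Z)-but-2-ene-1,4-diol | OC/C=C\CO | starting material
5 | ethyl (3R,5E)-3,7-dihydroxyhept-5-enoate | CCOC(=O)C[C@H](O)C/C=C/CO | intermediate
6 | benzaldehyde dimethyl acetal | COC(OC)c1ccccc1 | starting material
7 | ethyl (3R,5S)-3,5-dihydroxyhept-6-enoate (the syn epimer that is trapped; its C5 epimer interconverts with it) | CCOC(=O)C[C@H](O)C[C@H](O)C=C | intermediate (not isolated)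
8 | ethyl 2-[(2S,4R,6S)-6-ethenyl-2-phenyl-1,3-dioxan-4-yl]acetate (all-cis) | CCOC(=O)C[C@H]1C[C@@H](C=C)O[C@@H](c2ccccc2)O1 | intermediate
9 | B-alkyl-9-borabicyclo[3.3.1]nonane adduct of 8 (boron on C9, dioxane unchanged) | CCOC(=O)C[C@H]1C[C@@H](CCB3C4CCCC3CCC4)O[C@@H](c2ccccc2)O1 | intermediate (not isolated)
10 | ethyl 2-[(2R,4R,6R)-6-(2-hydroxyethyl)-2-phenyl-1,3-dioxan-4-yl]acetate (all-cis) | CCOC(=O)C[C@H]1C[C@@H](CCO)O[C@@H](c2ccccc2)O1 | intermediate
11 | ethyl 2-[(2R,4R,6S)-6-(2-oxoethyl)-2-phenyl-1,3-dioxan-4-yl]acetate (all-cis) | CCOC(=O)C[C@H]1C[C@@H](CC=O)O[C@@H](c2ccccc2)O1 | intermediate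
12 | undecan-2-one | CCCCCCCCCC(C)=O | starting material
13 | lithium undec-1-en-2-olate | [Li+].[O-]C(=C)CCCCCCCCC | intermediate (not isolated)
14 | trimethyl(undec-1-en-2-yloxy)silane | C=C(CCCCCCCCC)O[Si](C)(C)C | intermediate
15 | ethyl 2-[(2R,4R,6R)-6-[(2R)-2-hydroxy-4-oxotridecyl]-2-phenyl-1,3-dioxan-4-yl]acetate | CCOC(=O)C[C@H]1C[C@@H](C[C@@H](O)CC(=O)CCCCCCCCC)O[C@@H](c2ccccc2)O1 | intermediate
16 | diethylboron chelate of 15 (C9–O–BEt2 coordinated to the C11 carbonyl) | CCOC(=O)C[C@H]1C[C@@H](C[C@@H](OB(CC)CC)CC(=O)CCCCCCCCC)O[C@@H](c2ccccc2)O1 | intermediate (not isolated)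
17 | ethyl 2-[(2R,4R,6R)-6-[(2S,4S)-2,4-dihydroxytridecyl]-2-phenyl-1,3-dioxan-4-yl]acetate | CCOC(=O)C[C@H]1C[C@@H](C[C@@H](O)C[C@@H](O)CCCCCCCCC)O[C@@H](c2ccccc2)O1 | intermediate
18 | ethyl 2-[(2R,4R,6S)-6-{[(4R,6S)-2,2-dimethyl-6-nonyl-1,3-dioxan-4-yl]methyl}-2-phenyl-1,3-dioxan-4-yl]acetate | CCOC(=O)C[C@H]1C[C@@H](C[C@@H]3C[C@H](CCCCCCCCC)OC(C)(C)O3)O[C@@H](c2ccccc2)O1 | intermediate
19 | tert-butyl 4-[(2R,4R,6S)-6-{[(4R,6S)-2,2-dimethyl-6-nonyl-1,3-dioxan-4-yl]methyl}-2-phenyl-1,3-dioxan-4-yl]-3-oxobutanoate | CC(C)(C)OC(=O)CC(=O)C[C@H]1C[C@@H](C[C@@H]3C[C@H](CCCCCCCCC)OC(C)(C)O3)O[C@@H](c2ccccc2)O1 | intermediate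
20 | (5R,7R,9S,11S)-5,7,9,11-tetrahydroxy-3-oxoicosanoic acid | CCCCCCCCC[C@H](O)C[C@H](O)C[C@@H](O)C[C@@H](O)CC(=O)CC(=O)O | intermediate (not isolated)
21 | (6R)-4-hydroxy-6-[(2R,4S,6S)-2,4,6-trihydroxypentadecyl]-5,6-dihydro-2H-pyran-2-one | CCCCCCCCC[C@H](O)C[C@H](O)C[C@@H](O)C[C@@H]1CC(O)=CC(=O)O1 | target

## Step count and least certain steps

Total: 12 steps. Longest linear sequence: 11 steps (steps 1–6 and 8–12); step 7 is a one-step branch.

Step 4 (key step). The most likely failure is incomplete funnelling. The [3,3] equilibrium lies on the side of the primary allylic alcohol, so the outcome depends on acetal capture being faster than side processes of the perrhenate: ionisation of the allylic C–O bond with elimination or etherification, and deactivation of the catalyst by the methanol set free or by chelation to the β-hydroxy ester. If acetal exchange stops early, the anti acetal is not drained and the syn selectivity drops. The fallback sets out from 5 and comes back at 8, with the C7 centre set by a reagent instead of by equilibrium. Geometrically pure E-5 is needed for it. Sharpless asymmetric epoxidation (Ti(OiPr)4, L-(+)-diethyl tartrate, t-BuOOH, 4 Å sieves, CH2Cl2, −20 °C) should give ethyl (3R)-3-hydroxy-4-[(2S,3S)-3-(hydroxymethyl)oxiran-2-yl]butanoate F1. Selective iodination of the primary hydroxyl (I2, PPh3, imidazole, 0 °C) gives ethyl (3R)-3-hydroxy-4-[(2S,3R)-3-(iodomethyl)oxiran-2-yl]butanoate F2. Zn dust in EtOH opens the epoxide by reductive β-elimination to the transposed diol 7, this time isolated, and 6 with catalytic camphorsulfonic acid closes it to 8.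

Step 8. Two things may go wrong: weak facial selectivity, because the β-oxygen sits in a dioxane whose two oxygens can compete for the Lewis acid, and Lewis-acid opening of the benzylidene acetal by the enol silane. The fallback sets out from 11 and comes back at 17, and it reverses the order in which C9 and C11 are set. MeMgBr (THF, −78 °C) adds to the aldehyde to give ethyl 2-[(2R,4R,6R)-6-(2-hydroxypropyl)-2-phenyl-1,3-dioxan-4-yl]acetate F6 as a mixture of carbinol epimers. Dess–Martin oxidation gives the methyl ketone ethyl 2-[(2R,4R,6S)-6-(2-oxopropyl)-2-phenyl-1,3-dioxan-4-yl]acetate F7. Its dibutylboron enolate (Bu2BOTf, iPr2NEt, Et2O, −78 °C) adds to decanal with 1,5-anti induction from the β-acetal oxygen, which is known to be strong for benzylidene-type acetals, to give ethyl 2-[(2R,4R,6S)-6-[(4S)-4-hydroxy-2-oxotridecyl]-2-phenyl-1,3-dioxan-4-yl]acetate F8. Et2BOMe/NaBH4 then reduces the C9 ketone syn to the C11 hydroxyl, which is 17.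

Step 12. The risk is one of timing: ionisation of the tert-butyl ester ahead of acetal hydrolysis would leave a β-keto acid that cannot yet lactonise and may decarboxylate. In addition, O7 can close on the C3 ketone and the hemiketal may dehydrate. The fallback sets out from 19 and comes back at 21 without any free β-keto acid. Hydrogenolysis (H2, Pd(OH)2/C, EtOAc) removes only the benzylidene acetal and gives tert-butyl (5R,7S)-8-[(4R,6S)-2,2-dimethyl-6-nonyl-1,3-dioxan-4-yl]-5,7-dihydroxy-3-oxooctanoate F9. Heating in toluene at 110 °C expels tert-butanol to an acyl ketene, which O5 captures intramolecularly to give (6R)-6-{(2R)-3-[(4R,6S)-2,2-dimethyl-6-nonyl-1,3-dioxan-4-yl]-2-hydroxypropyl}-4-hydroxy-5,6-dihydro-2H-pyran-2-one F10. Mild aqueous acid (AcOH/H2O 4:1, 40 °C) then removes the acetonide to give 21.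

Step 2. The basic Grignard reagent may deprotonate α to the ester and open the epoxide by β-elimination, or add to the ester, before the copper-mediated opening takes place. The fallback sets out from 2 and comes back at 8; it avoids both the Grignard reagent and the metathesis. The lithium acetylide of tert-butyldimethyl(prop-2-yn-1-yloxy)silane with BF3·OEt2 (THF, −78 °C) opens the epoxide at its terminus to give ethyl (3R)-7-[(tert-butyldimethylsilyl)oxy]-3-hydroxyhept-5-ynoate F3. Semihydrogenation (H2, Pd/CaCO3 poisoned with Pb(OAc)2, quinoline) gives ethyl (3R,5Z)-7-[(tert-butyldimethylsilyl)oxy]-3-hydroxyhept-5-enoate F4. Bu4NF buffered with AcOH gives ethyl (3R,5Z)-3,7-dihydroxyhept-5-enoate F5, the Z isomer of 5, which enters step 4 in its place and should give 8 because the reversible shift erases alkene geometry.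

## Further compounds

F1 | step 4 | ethyl (3R)-3-hydroxy-4-[(2S,3S)-3-(hydroxymethyl)oxiran-2-yl]butanoate | CCOC(=O)C[C@H](O)C[C@@H]1O[C@H]1CO
F2 | step 4 | ethyl (3R)-3-hydroxy-4-[(2S,3R)-3-(iodomethyl)oxiran-2-yl]butanoate | CCOC(=O)C[C@H](O)C[C@@H]1O[C@H]1CI
F3 | step 2 | ethyl (3R)-7-[(tert-butyldimethylsilyl)oxy]-3-hydroxyhept-5-ynoate | CCOC(=O)C[C@H](O)CC#CCO[Si](C)(C)C(C)(C)C
F4 | step 2 | ethyl (3R,5Z)-7-[(tert-butyldimethylsilyl)oxy]-3-hydroxyhept-5-enoate | CCOC(=O)C[C@H](O)C/C=C\CO[Si](C)(C)C(C)(C)C
F5 | step 2 | ethyl (3R,5Z)-3,7-dihydroxyhept-5-enoate | CCOC(=O)C[C@H](O)C/C=C\CO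
F6 | step 8 | ethyl 2-[(2R,4R,6R)-6-(2-hydroxypropyl)-2-phenyl-1,3-dioxan-4-yl]acetate (both carbinol epimers) | CCOC(=O)C[C@H]1C[C@@H](CC(C)O)O[C@@H](c2ccccc2)O1
F7 | step 8 | ethyl 2-[(2R,4R,6S)-6-(2-oxopropyl)-2-phenyl-1,3-dioxan-4-yl]acetate | CCOC(=O)C[C@H]1C[C@@H](CC(C)=O)O[C@@H](c2ccccc2)O1
F8 | step 8 | ethyl 2-[(2R,4R,6S)-6-[(4S)-4-hydroxy-2-oxotridecyl]-2-phenyl-1,3-dioxan-4-yl]acetate | CCOC(=O)C[C@H]1C[C@@H](CC(=O)C[C@@H](O)CCCCCCCCC)O[C@@H](c2ccccc2)O1
F9 | step 12 | tert-butyl (5R,7S)-8-[(4R,6S)-2,2-dimethyl-6-nonyl-1,3-dioxan-4-yl]-5,7-dihydroxy-3-oxooctanoate | CC(C)(C)OC(=O)CC(=O)C[C@H](O)C[C@H](O)C[C@@H]1C[C@H](CCCCCCCCC)OC(C)(C)O1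
F10 | step 12 | (6R)-6-{(2R)-3-[(4R,6S)-2,2-dimethyl-6-nonyl-1,3-dioxan-4-yl]-2-hydroxypropyl}-4-hydroxy-5,6-dihydro-2H-pyran-2-one | CCCCCCCCC[C@H]1C[C@@H](C[C@@H](O)C[C@@H]2CC(O)=CC(=O)O2)OC(C)(C)O1
A1 | alternative 1 | (2S)-1-{2-[(2S)-2-(tert-butyldimethylsilyloxy)undecyl]-1,3-dithian-2-yl}pent-4-en-2-ol | CCCCCCCCC[C@H](O[Si](C)(C)C(C)(C)C)CC1(SCCCS1)C[C@@H](O)CC=C
A2 | alternative 1 | 2-(tert-butyldimethylsilyl)-1,3-dithiane | CC(C)(C)[Si](C)(C)C1SCCCS1
A3 | alternative 1 | (2S)-2-nonyloxirane | CCCCCCCCC[C@H]1CO1
A4 | alternative 1 | (2S)-2-(prop-2-en-1-yl)oxirane | C=CC[C@H]1CO1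
A5 | alternative 2 | 8-oxabicyclo[3.2.1]oct-6-en-3-one (meso) | O=C1C[C@H]2C=C[C@@H](C1)O2
A6 | alternative 2 | furan | c1ccoc1
A7 | alternative 2 | 1,1,3,3-tetrabromopropan-2-one | O=C(C(Br)Br)C(Br)Br
A8 | alternative 3 | (6R)-6-{(2R)-2-[(tert-butyldimethylsilyl)oxy]-3-[(4S,6S)-2,2-dimethyl-6-nonyl-1,3-dioxan-4-yl]propyl}-4-hydroxy-5,6-dihydro-2H-pyran-2-one | CCCCCCCCC[C@H]1C[C@@H](C[C@@H](O[Si](C)(C)C(C)(C)C)C[C@@H]2CC(O)=CC(=O)O2)OC(C)(C)O1
A9 | alternative 3 | methyl (3R,5R)-3-(2-bromoacetoxy)-5-[(tert-butyldimethylsilyl)oxy]-6-[(4S,6S)-2,2-dimethyl-6-nonyl-1,3-dioxan-4-yl]hexanoate | CCCCCCCCC[C@H]1C[C@@H](C[C@@H](O[Si](C)(C)C(C)(C)C)C[C@H](CC(=O)OC)OC(=O)CBr)OC(C)(C)O1
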